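**Plan**

1. Numbering (avarane): ring A = C1–C4, C5, C10; ring B = C5–C10; C4 carries =CH2; C5, C8 and C9 carry CH3; C9 carries C11H2–quinone.
2. Retrosynthesis: hydroxyquinone ⇐ tetramethoxyarene; C4=CH2 ⇐ C4=O; C5–CH3 ⇐ reductive methylation of the enone C4(=O)–C5=C6; C11–aryl ⇐ C11 aldehyde + aryllithium; last, ring B is cut at C7–C8 and C9–C10.
3. Enabling feature: in ring B the cis C8/C9 methyl pair, with the one-carbon branch C11 on quaternary C9, is the retron of (E)-2-methylbut-2-enal; C5=C6 next to the C4 carbonyl is what a 2-vinylcyclohex-2-enone ketal (ring A) leaves after a [4+2] addition.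
4. Forward: ring A bromoenone → ketal → vinyl diene; ring B is closed by a catalytic enantioselective Diels–Alder reaction; the arene is joined at C11 and the carbinol oxygen removed; the enone is unmasked, C5 methylated, C4 methylenated; the arene is oxidised and hydrolysed to the hydroxyquinone.
5. Stereochemistry: C8, C9 and C10 arise together in the cycloaddition (E geometry of the enal, formyl-exo topology, catalyst-controlled face); C5 is set by substrate control, the axial C9 methyl blocking the face that would give the trans-decalin.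

Key step: step 3

Remark: C11 is created in step 4 as a mixture of epimers and becomes CH2 in step 5, so its configuration is left open in 8–10.

**Step 1**
Reactants: 1 2-bromocyclohex-2-en-1-one
Product: 2 6-bromo-1,4-dioxaspiro[4.5]dec-6-ene
Conditions: ethane-1,2-diol (3 equiv), p-TsOH·H2O (cat.), benzene, reflux, Dean–Stark
Reagents that add atoms: ethane-1,2-diol, OCCO
Why: Acid-catalysed ketalisation with azeotropic removal of water; the α-bromo substituent keeps the double bond in place, so the allylic ketal should form without β,γ-migration.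

**Step 2**
Reactants: 2 6-bromo-1,4-dioxaspiro[4.5]dec-6-ene
Product: 3 6-ethenyl-1,4-dioxaspiro[4.5]dec-6-ene
Conditions: 2-ethenyl-4,4,5,5-tetramethyl-1,3,2-dioxaborolane (1.3 equiv), PdCl2(dppf) (5 mol%; dppf = 1,1'-bis(diphenylphosphino)ferrocene), K2CO3, 1,4-dioxane/H2O, 80 °C
Reagents that add atoms: 2-ethenyl-4,4,5,5-tetramethyl-1,3,2-dioxaborolane, C=CB1OC(C)(C)C(C)(C)O1
Why: Suzuki–Miyaura coupling of an alkenyl bromide under basic conditions that leave the ketal untouched.

**Step 3**
Reactants: 3 6-ethenyl-1,4-dioxaspiro[4.5]dec-6-ene; 4 (E)-2-methylbut-2-enal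
Product: 5 (1R,2S,8aS)-5,5-(ethylenedioxy)-1,2-dimethyl-1,2,3,5,6,7,8,8a-octahydronaphthalene-1-carbaldehyde (avarane 8S,9R,10S; C4 ketal; C5=C6; CHO = C11)
Conditions: (R)-1-(2-methylphenyl)-3,3-diphenyltetrahydro-1H,3H-pyrrolo[1,2-c][1,3,2]oxazaborole (20 mol%) activated with HN(SO2CF3)2 (18 mol%), CH2Cl2, −78 → −20 °C
Reagents that add atoms: none
Why: Coordination of the formyl oxygen of 4 to the cationic boron lowers the enal LUMO, and a concerted, asynchronous [4+2] cycloaddition with the s-cis diene of 3 follows; the closest known reaction type is the oxazaborolidinium-catalysed enantioselective Diels–Alder reaction of α-substituted α,β-enals. Ring B is closed in an intermolecular [4+2] mode by the C7–C8 and C9–C10 bonds, and the new C5=C6 bond stays next to the masked C4 carbonyl. The C8/C9 relation (cis methyls, formyl trans to the C8 methyl) is carried over suprafacially from the E geometry of 4; C10 relative to C9 follows from the formyl-exo transition state that α-substituted enals favour with this catalyst class (formyl cis to H10); the absolute sense comes from the (R)-catalyst, whose aryl group shields one face of the s-trans enal held by B–O coordination and a formyl C–H···O contact. The step needs "ortho" regiochemistry (formyl-bearing C9 to the ring terminus C10, C8 to the CH2 terminus C7), which the alkyl-substituted diene terminus, the electron-poor ketal carbon on C5 and the pairing of the β-methyl carbon with the unsubstituted terminus should all favour. It also needs exo selectivity, which should be reinforced because the endo mode would push the boron-bound formyl group against the dioxolane oxygen under C5; the low temperature and a slight deficit of acid relative to oxazaborolidine should keep the allylic ketal intact. The reaction is a pure addition in which every atom of 3 and 4 is kept in 5, so the two partners are used in equimolar amounts.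

**Step 4**
Reactants: 5 the cycloadduct aldehyde; 6 1,2,4,5-tetramethoxybenzene
Product: 10 O-{[(1R,2S,8aS)-5,5-(ethylenedioxy)-1,2-dimethyl-1,2,3,5,6,7,8,8a-octahydronaphthalen-1-yl](2,3,5,6-tetramethoxyphenyl)methyl} S-methyl carbonodithioate (both C11 epimers), via aryllithium 7 (not isolated), via lithium alkoxide 8 (not isolated), via lithium xanthate 9 (not isolated)
Conditions: 6, n-BuLi, THF, 0 °C → rt; then 5, −78 → 0 °C; then CS2, 0 °C → rt; then MeI, rt
Reagents that add atoms: carbon disulfide, S=C=S; iodomethane, CI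
Why: Directed ortho-lithiation of 6 between two methoxy groups gives 7, which adds 1,2 to the non-enolisable neopentyl aldehyde, and the alkoxide is trapped in the same flask as the S-methyl xanthate (first half of a Barton–McCombie deoxygenation); the new carbinol centre is of no consequence.

**Step 5**
Reactants: 10 the xanthate
Product: 11 (1R,2S,8aS)-5,5-(ethylenedioxy)-1,2-dimethyl-1-[(2,3,5,6-tetramethoxyphenyl)methyl]-1,2,3,5,6,7,8,8a-octahydronaphthalene
Conditions: Bu3SnH (2 equiv), AIBN (cat.), toluene, 110 °C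
Reagents that add atoms: none
Why: Barton–McCombie radical deoxygenation; the stabilised benzylic C11 radical is reduced by Bu3SnH and has only 4-exo or 5-endo paths to C5=C6, so it should not cyclise and no stereocentre is touched.

**Step 6**
Reactants: 11 the ketal
Product: 12 (4aS,5R,6S)-5,6-dimethyl-5-[(2,3,5,6-tetramethoxyphenyl)methyl]-3,4,4a,5,6,7-hexahydronaphthalen-1(2H)-one
Conditions: 1 M HCl, THF, rt
Reagents that add atoms: water, O
Why: Acid-catalysed ketal hydrolysis unmasks the C4 ketone, which is conjugated with C5=C6 from the outset, so no double-bond shift is needed and C8–C10 cannot epimerise.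

**Step 7**
Reactants: 12 the enone
Product: 14 (4aS,5R,6S,8aR)-5,6,8a-trimethyl-5-[(2,3,5,6-tetramethoxyphenyl)methyl]octahydronaphthalen-1(2H)-one, via lithium enolate 13 (not isolated)
Conditions: Li (2.1 equiv), NH3(l)/THF, t-BuOH (1.0 equiv), −78 °C; then MeI (excess), −78 → −33 °C
Reagents that add atoms: iodomethane, CI
Why: Stork reductive alkylation gives the C4(OLi)=C5 enolate regiospecifically; ring B of this enolate is a chair whose axial C9 methyl lies 1,3 to C5, so iodomethane should attack C5 from the opposite face, cis to H10, and give the 5R cis-decalin.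

**Step 8**
Reactants: 14 the ketone
Product: 15 1,2,4,5-tetramethoxy-3-{[(1R,2S,4aR,8aS)-1,2,4a-trimethyl-5-methylidenedecahydronaphthalen-1-yl]methyl}benzene
Conditions: Ph3PCH3Br (5 equiv), KOtBu (4.5 equiv), toluene, 100 °C
Reagents that add atoms: methyltriphenylphosphonium bromide, C[P+](c1ccccc1)(c1ccccc1)c1ccccc1.[Br-]
Why: Wittig methylenation with excess ylide at raised temperature, the usual answer to a ketone flanked by a quaternary carbon; C5 is quaternary and cannot epimerise.

**Step 9**
Reactants: 15 the tetramethoxyarene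
Product: 16 2,5-dimethoxy-3-{[(1R,2S,4aR,8aS)-1,2,4a-trimethyl-5-methylidenedecahydronaphthalen-1-yl]methyl}cyclohexa-2,5-diene-1,4-dione
Conditions: (NH4)2Ce(NO3)6 (2.5 equiv), MeCN/H2O, 0 °C
Reagents that add atoms: water, O
Why: Oxidative demethylation of a 1,4-dimethoxyarene by tetravalent cerium; the two para pairs of methoxy groups are equivalent by symmetry, so a single para-quinone should form, and the isolated alkene should survive at 0 °C.

**Step 10**
Reactants: 16 the dimethoxyquinone
Product: 17 2-hydroxy-5-methoxy-3-{[(1R,2S,4aR,8aS)-1,2,4a-trimethyl-5-methylidenedecahydronaphthalen-1-yl]methyl}cyclohexa-2,5-diene-1,4-dione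
Conditions: KOH (2 M aq, 3 equiv), MeOH, 0 °C → rt; then 1 M HCl
Reagents that add atoms: potassium hydroxide, [K+].[OH-]
Why: Addition–elimination of hydroxide at a vinylogous ester carbon; the methoxy group flanked by a carbonyl and the bulky alkyl substituent is twisted out of conjugation and should be the more labile, and the hydroxyquinone anion formed resists a second hydrolysis.

**Compound list**

1 | 2-bromocyclohex-2-en-1-one | O=C1CCCC=C1Br | starting material
2 | 6-bromo-1,4-dioxaspiro[4.5]dec-6-ene | BrC1=CCCCC12OCCO2 | intermediate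
3 | 6-ethenyl-1,4-dioxaspiro[4.5]dec-6-ene | C=CC1=CCCCC12OCCO2 | intermediate
4 | (E)-2-methylbut-2-enal | C/C=C(\C)C=O | starting material
5 | (1R,2S,8aS)-5,5-(ethylenedioxy)-1,2-dimethyl-1,2,3,5,6,7,8,8a-octahydronaphthalene-1-carbaldehyde | C12(OCCO1)CCC[C@H]3[C@](C)(C=O)[C@@H](C)CC=C23 | intermediate
6 | 1,2,4,5-tetramethoxybenzene | COc1cc(OC)c(OC)cc1OC | starting material
7 | 2,3,5,6-tetramethoxyphenyllithium | [Li]c1c(OC)c(OC)cc(OC)c1OC | intermediate
8 | lithium [(1R,2S,8aS)-5,5-(ethylenedioxy)-1,2-dimethyl-1,2,3,5,6,7,8,8a-octahydronaphthalen-1-yl](2,3,5,6-tetramethoxyphenyl)methanolate | C12(OCCO1)CCC[C@H]3[C@](C)(C([O-])c4c(OC)c(OC)cc(OC)c4OC)[C@@H](C)CC=C23.[Li+] | intermediate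
9 | lithium O-{[(1R,2S,8aS)-5,5-(ethylenedioxy)-1,2-dimethyl-1,2,3,5,6,7,8,8a-octahydronaphthalen-1-yl](2,3,5,6-tetramethoxyphenyl)methyl} carbonodithioate | C12(OCCO1)CCC[C@H]3[C@](C)(C(OC(=S)[S-])c4c(OC)c(OC)cc(OC)c4OC)[C@@H](C)CC=C23.[Li+] | intermediate
10 | O-{[(1R,2S,8aS)-5,5-(ethylenedioxy)-1,2-dimethyl-1,2,3,5,6,7,8,8a-octahydronaphthalen-1-yl](2,3,5,6-tetramethoxyphenyl)methyl} S-methyl carbonodithioate | C12(OCCO1)CCC[C@H]3[C@](C)(C(OC(=S)SC)c4c(OC)c(OC)cc(OC)c4OC)[C@@H](C)CC=C23 | intermediate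
11 | (1R,2S,8aS)-5,5-(ethylenedioxy)-1,2-dimethyl-1-[(2,3,5,6-tetramethoxyphenyl)methyl]-1,2,3,5,6,7,8,8a-octahydronaphthalene | C12(OCCO1)CCC[C@H]3[C@](C)(Cc4c(OC)c(OC)cc(OC)c4OC)[C@@H](C)CC=C23 | intermediate
12 | (4aS,5R,6S)-5,6-dimethyl-5-[(2,3,5,6-tetramethoxyphenyl)methyl]-3,4,4a,5,6,7-hexahydronaphthalen-1(2H)-one | O=C1CCC[C@H]2[C@](C)(Cc3c(OC)c(OC)cc(OC)c3OC)[C@@H](C)CC=C12 | intermediate
13 | lithium (4aS,5R,6S)-5,6-dimethyl-5-[(2,3,5,6-tetramethoxyphenyl)methyl]-2,3,4,4a,5,6,7,8-octahydronaphthalen-1-olate | [Li+].[O-]C=1CCC[C@H]2[C@](C)(Cc3c(OC)c(OC)cc(OC)c3OC)[C@@H](C)CCC2=1 | intermediate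
14 | (4aS,5R,6S,8aR)-5,6,8a-trimethyl-5-[(2,3,5,6-tetramethoxyphenyl)methyl]octahydronaphthalen-1(2H)-one | O=C1CCC[C@H]2[C@](C)(Cc3c(OC)c(OC)cc(OC)c3OC)[C@@H](C)CC[C@@]12C | intermediate
15 | 1,2,4,5-tetramethoxy-3-{[(1R,2S,4aR,8aS)-1,2,4a-trimethyl-5-methylidenedecahydronaphthalen-1-yl]methyl}benzene | C=C1CCC[C@H]2[C@](C)(Cc3c(OC)c(OC)cc(OC)c3OC)[C@@H](C)CC[C@@]12C | intermediate
16 | 2,5-dimethoxy-3-{[(1R,2S,4aR,8aS)-1,2,4a-trimethyl-5-methylidenedecahydronaphthalen-1-yl]methyl}cyclohexa-2,5-diene-1,4-dione | C=C1CCC[C@H]2[C@](C)(CC3=C(OC)C(=O)C=C(OC)C3=O)[C@@H](C)CC[C@@]12C | intermediate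
17 | 2-hydroxy-5-methoxy-3-{[(1R,2S,4aR,8aS)-1,2,4a-trimethyl-5-methylidenedecahydronaphthalen-1-yl]methyl}cyclohexa-2,5-diene-1,4-dione | C=C1CCC[C@H]2[C@](C)(CC3=C(O)C(=O)C=C(OC)C3=O)[C@@H](C)CC[C@@]12C | target

**Step count**

Total: 10 steps. Longest linear sequence: 10 steps (1 → 17); 4 and 6 enter as purchased compounds.

**Steps most likely to fail**

Step 3. The risks are insufficient exo/endo discrimination, insufficient or reversed enantiofacial discrimination, and ionisation of the allylic ketal by the cationic boron catalyst. The exo preference is argued from α-substituted enals with cyclic dienes and is less certain for an acyclic diene terminus. The fallback replaces catalyst control by substrate control; it sets out from 1 and returns at 12. Reduction of 1 with BH3·SMe2 and (S)-1-methyl-3,3-diphenyltetrahydro-1H,3H-pyrrolo[1,2-c][1,3,2]oxazaborole should give (R)-2-bromocyclohex-2-en-1-ol F1. Silylation (TBSCl, imidazole) gives the silyl ether (R)-[(2-bromocyclohex-2-en-1-yl)oxy](tert-butyl)dimethylsilane F2, and vinylation as in step 2 gives the diene (R)-tert-butyl[(2-ethenylcyclohex-2-en-1-yl)oxy]dimethylsilane F3. Cycloaddition with 4 under the bulky, exo-directing Lewis acid Al(OC6H3-2,6-Ph2)3 should take place anti to the pseudoaxial silyloxy group and give the silyloxy aldehyde F4 with the C8–C10 configuration of 5. Treatment with 7, CS2 and MeI as in step 4 leads through the lithium alkoxide F5 and the lithium xanthate F6 to the xanthate F7. Bu3SnH then gives the deoxygenated silyl ether F8, Bu4NF the allylic alcohol F9, and Dess–Martin periodinane the enone 12.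

Step 7. The risks are over-reduction of the ketone or of the electron-rich arene, and proton transfer in the enolate leading to methylation at C3 or to polymethylation. The fallback replaces the dissolving-metal reduction; it sets out from 12 and returns at 14. 1,4-Hydrosilylation with Et3SiH and RhCl(PPh3)3 should give the triethylsilyl enol ether F10; MeLi in THF regenerates the lithium enolate 13 free of proton donors, and MeI then gives 14 under the same facial control.

Step 10. The risks are attack of hydroxide at the other methoxy-bearing carbon, and double hydrolysis. The fallback sets out from 16 and returns at 17. Exhaustive hydrolysis (NaOH, aqueous EtOH, 50 °C) should give the dihydroxyquinone F11; acid-catalysed vinylogous esterification (MeOH, HC(OMe)3, cat. p-TsOH, rt) should then methylate only the hydroxyl-bearing carbon flanked by C–H, the less hindered one, and give 17.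

**Further compounds**

F1 | step 3 | (R)-2-bromocyclohex-2-en-1-ol | O[C@@H]1CCCC=C1Br
F2 | step 3 | (R)-[(2-bromocyclohex-2-en-1-yl)oxy](tert-butyl)dimethylsilane | CC(C)(C)[Si](C)(C)O[C@@H]1CCCC=C1Br
F3 | step 3 | (R)-tert-butyl[(2-ethenylcyclohex-2-en-1-yl)oxy]dimethylsilane | CC(C)(C)[Si](C)(C)O[C@@H]1CCCC=C1C=C
F4 | step 3 | (1R,2S,5R,8aR)-5-[(tert-butyldimethylsilyl)oxy]-1,2-dimethyl-1,2,3,5,6,7,8,8a-octahydronaphthalene-1-carbaldehyde | CC(C)(C)[Si](C)(C)O[C@@H]1CCC[C@H]2[C@](C)(C=O)[C@@H](C)CC=C12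
F5 | step 3 | lithium {(1R,2S,5R,8aR)-5-[(tert-butyldimethylsilyl)oxy]-1,2-dimethyl-1,2,3,5,6,7,8,8a-octahydronaphthalen-1-yl}(2,3,5,6-tetramethoxyphenyl)methanolate | CC(C)(C)[Si](C)(C)O[C@@H]1CCC[C@H]2[C@](C)(C([O-])c3c(OC)c(OC)cc(OC)c3OC)[C@@H](C)CC=C12.[Li+]
F6 | step 3 | lithium O-[{(1R,2S,5R,8aR)-5-[(tert-butyldimethylsilyl)oxy]-1,2-dimethyl-1,2,3,5,6,7,8,8a-octahydronaphthalen-1-yl}(2,3,5,6-tetramethoxyphenyl)methyl] carbonodithioate | CC(C)(C)[Si](C)(C)O[C@@H]1CCC[C@H]2[C@](C)(C(OC(=S)[S-])c3c(OC)c(OC)cc(OC)c3OC)[C@@H](C)CC=C12.[Li+]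
F7 | step 3 | O-[{(1R,2S,5R,8aR)-5-[(tert-butyldimethylsilyl)oxy]-1,2-dimethyl-1,2,3,5,6,7,8,8a-octahydronaphthalen-1-yl}(2,3,5,6-tetramethoxyphenyl)methyl] S-methyl carbonodithioate | CC(C)(C)[Si](C)(C)O[C@@H]1CCC[C@H]2[C@](C)(C(OC(=S)SC)c3c(OC)c(OC)cc(OC)c3OC)[C@@H](C)CC=C12
F8 | step 3 | tert-butyldimethyl({(1R,4aS,5R,6S)-5,6-dimethyl-5-[(2,3,5,6-tetramethoxyphenyl)methyl]-1,2,3,4,4a,5,6,7-octahydronaphthalen-1-yl}oxy)silane | CC(C)(C)[Si](C)(C)O[C@@H]1CCC[C@H]2[C@](C)(Cc3c(OC)c(OC)cc(OC)c3OC)[C@@H](C)CC=C12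
F9 | step 3 | (1R,4aS,5R,6S)-5,6-dimethyl-5-[(2,3,5,6-tetramethoxyphenyl)methyl]-1,2,3,4,4a,5,6,7-octahydronaphthalen-1-ol | O[C@@H]1CCC[C@H]2[C@](C)(Cc3c(OC)c(OC)cc(OC)c3OC)[C@@H](C)CC=C12
F10 | step 7 | triethyl({(4aS,5R,6S)-5,6-dimethyl-5-[(2,3,5,6-tetramethoxyphenyl)methyl]-2,3,4,4a,5,6,7,8-octahydronaphthalen-1-yl}oxy)silane | CC[Si](CC)(CC)OC=1CCC[C@H]2[C@](C)(Cc3c(OC)c(OC)cc(OC)c3OC)[C@@H](C)CCC2=1
F11 | step 10 | 2,5-dihydroxy-3-{[(1R,2S,4aR,8aS)-1,2,4a-trimethyl-5-methylidenedecahydronaphthalen-1-yl]methyl}cyclohexa-2,5-diene-1,4-dione | C=C1CCC[C@H]2[C@](C)(CC3=C(O)C(=O)C=C(O)C3=O)[C@@H](C)CC[C@@]12C
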